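## Structural features

The target is a homodimer of two 5,6,7,8-tetrahydronaphthalen-2-ol units (7-hydroxy-cis-calamenene skeletons) joined by one aryl–aryl bond. Each half is numbered here as a tetralin: C1 (CH–CH3) to C4 (CH–isopropyl) in the saturated ring, C4a and C8a at the ring fusion, C5 (aryl CH), C6 (aryl C–CH3), C7 (C–OH) and C8, and the halves are linked C8–C8' so that each hydroxyl is ortho to the biaryl bond. Both benzene rings are pentasubstituted and the axis has four ortho substituents (two OH, two C8a with the C1 methyl groups close by), so a late aryl–aryl coupling would be hard and rotation about C8–C8' is probably slow. The four stereocentres, C1 and C4 of each half, are all S; within a half they are not adjacent but 1,4-related across the saturated ring and cis, and all are benzylic tertiary C–H centres. The fragile parts are the electron-rich 2,2'-biphenol (oxidation) and the benzylic C1–H and C4–H bonds (dehydrogenation toward a naphthalene, or epimerisation through cations or radicals). The real difficulty is the crowded C8–C8' bond between two fully substituted arenes, together with a cis C1/C4 pair of the same absolute sense in both halves. The key step uses two facts: C7–C8–C8'–C7' is a linear four-carbon unit that can be the two triple bonds of a conjugated diyne carrying acetyl groups as masked C7 oxygens, and C8a, C4a, C5 and C6 (with its methyl) are the diene of a propenylcyclohexene whose ring already holds C1 and C4.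

## Logic of the disconnections

**18 ⇒ 16 ⇒ 14.** The C7–O and C7'–O bonds are traced back, through the O–acyl bonds of 16, to the C7–C(acyl) bonds of 14 (oxygen insertion read backwards). This replaces the oxidation-prone biphenol by a robust diketone whose acetyl groups are exactly the activating groups a cycloaddition needs. The forward demand is aryl-over-methyl migration at a carbonyl flanked by two ortho substituents, and an ester cleavage mild enough for the biphenol.

**14 ⇒ 12.** No skeletal bond is cut; the C6–H and C8a–H hydrogens of each half are put back, turning each arene into a cyclohexa-1,4-diene. That ring is the direct retron of a diene-plus-alkyne cycloaddition. The forward demand is a dehydrogenation that stops at the arene and leaves C1–H and C4–H alone.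

**12 ⇒ 6 + 10 (through 11).** C8–C8a and C6–C7 are cut in both halves. The hindered biaryl bond then never has to be made between two arenes: it is the sp–sp bond already present in 10, and both aromatic rings are built around it. A C34 skeleton falls into two identical C13 dienes and one C8 diyne. The forward demand is the same regiochemistry twice (acetyl next to the methyl-bearing carbon) and a second cycloaddition at an alkyne that has become crowded.

**10 ⇒ 8 ⇒ 7.** The central sp–sp bond is cut by oxidative homocoupling, which divides the C8 chain into two identical molecules of 7 after both carbonyls are stepped back to carbinols. The coupling is placed at the alcohol level because a terminal ynone would meet amine and copper acetylide chemistry as a strong conjugate acceptor; this is the one point where the shortest conceivable sequence (direct coupling of the terminal ynone) is not used. The cost is one oxidation, which must be neutral because 10 is highly electrophilic.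

**6 ⇒ 4 + 5.** The sp2–sp2 bond C4a–C5 is cut. A cross-coupling fixes both the position of the ring alkene (from the enol triflate) and the E geometry of the side chain (from the boronic acid). The s-cis diene then has only hydrogens on the inside, which the cycloaddition requires.

**4 ⇒ 2 ⇒ 1 (through 3).** The enol C–O bond is cut back to a ketone, and the ketone to its isopropylidene precursor. The methyl-bearing centre (C1 of the target) comes from the chiral pool in 1. The forward demand is enolisation away from the isopropyl-bearing carbon so that this centre (C4 of the target) survives. That centre is set in the hydrogenation without reliable control, so a separation is accepted here; this is the weakest point of the route to 6.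

## Other disconnections considered

Alternative 1: fourfold lithiation–borylation, then ring closure.
- **Cut:** C1–C2 and C3–C4 of both saturated rings (and C2–C3 one step later). The precursor is a preformed biaryl, the tetracarbamate A1, in which each future C1 and C4 is an enantiopure secondary benzylic carbamate.
- **Forward key step:** each carbamate would be deprotonated by an alkyllithium, the benzylic anion trapped by the vinylboronic ester A2, and the vinyl group shifted from boron to carbon with loss of carbamate. This gives the tetrakis(tertiary boronate) A3. Ring-closing metathesis, stereoretentive protodeboronation, alkene hydrogenation and O-demethylation would follow.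
- **In favour:** every stereocentre comes from a stereospecific 1,2-metallate shift on a carbinol of chosen configuration, so either enantiomer and either C1/C4 relationship can be programmed. On control of C4 this is better than the chosen plan, which takes C4 from an unselective hydrogenation and a separation.
- **Against:** the biaryl problem is not solved but moved into A1, a tetra-ortho-substituted biaryl with two hexasubstituted rings and four stereodefined carbinols. Four lithiation–borylations at neighbouring, very crowded benzylic positions risk slow borylation, reversible ate-complex formation and incomplete conversion, each multiplying diastereomers. Four tertiary benzylic C–B bonds must later be protonated with retention.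
- **Comparison:** structurally it grows the saturated rings onto an existing biaryl, whereas the chosen plan grows both arenes onto existing saturated rings and takes the biaryl bond from 10. Mechanistically both rest on stereospecific events; the ionic shifts give more stereochemical freedom, the pericyclic addition fewer sensitive organometallic stages. In step economy it needs A1 plus at least five operations after A3, well beyond the nine steps of the chosen route.

Alternative 2: hexayne double cyclotrimerisation.
- **Cut:** C4a–C8a, C5–C6 and C7–C8 in each half. The hexayne A4 has a central 1,3-diyne (C8a≡C8–C8'≡C8a'), each end tethered through the C1–C4 chain to a silyl alkyne and, through a silicon–oxygen tether, to an alkynyl boronate.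
- **Forward key step:** [Rh(cod)2]BF4 with BINAP (a cationic monovalent rhodium bisphosphine catalyst) would effect two intramolecular [2+2+2] cycloadditions to the bis(benzoxasilole) bis(boronate) A5. C–B oxidation to the C7 hydroxyl, C5–Si cleavage and reduction of the benzylic CH2–O to CH3 would follow.
- **In favour:** arene regiochemistry is fixed by tethers and not by electronic bias (better than the chosen plan). The arenes appear directly at the aromatic oxidation level, so no dehydrogenation threatens C1 and C4 (better). A chiral ligand could bias the sense of the new axis, which the chosen plan leaves open (better if an axial descriptor were required). Taking the biaryl bond from the sp–sp bond of a diyne is a point of equality.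
- **Against:** A4 is a long acyclic substrate whose two propargylic stereocentres per half must be set 1,4 along a chain with no ring to relay them. Alkynyl boronates and silyl alkynes are labile. The second cyclotrimerisation must occur at a diyne carbon already bonded to a hexasubstituted arene. Three functional-group corrections per half remain after A5.
- **Comparison:** both plans make the benzene rings de novo by cycloaddition; the alternative is more convergent in the ring-forming event but far longer overall, and it trades a chiral-pool ring for acyclic stereocontrol.

Alternative 3: biaryl bis-aryne Diels–Alder.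
- **Cut:** C1–C8a and C4–C4a in both halves. The resolved biaryl bis(silyl triflate) A6 would be converted by fluoride into arynes across C4a–C8a, each trapped by the (2E,4E)-diene A7 to give the bis(1,4-dihydronaphthalene) dimethyl ether A8. Hydrogenation and O-demethylation would follow.
- **In favour:** suprafacial addition across an E,E-diene fixes the cis C1/C4 relationship by mechanism, which is better than the chosen plan on that point. The sequence from a biaryl is short, and the axis is defined from the start.
- **Against:** nothing strong decides which diene terminus (methyl or isopropyl) bonds to C8a. The absolute configuration of four new centres would have to be relayed from the axis alone, and the axis loses one ortho substituent at the aryne stage and may rotate. Acyclic dienes with allylic hydrogens tend to give ene and [2+2] products with arynes. A6 needs its own multistep synthesis and a resolution.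
- **Comparison:** the chosen plan takes its absolute configuration from a chiral-pool centre that is never touched, so the sense of C1 is certain, while its C4 is less well controlled than the cis relationship would be here. Mechanistically both are concerted [4+2] additions, with roles exchanged (arene as dienophile there, arene as product here). Counting the preparation of A6, step economy is equal at best.

Key step: step 6

Assumption: no descriptor is attached to the C8–C8' axis, so its configuration is left open; if 14, 16 and 18 form as two slowly interconverting atropisomers, these are diastereomers and would be separated by chromatography at 16.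

## Route

Step 1
Reactants: 1 (S)-pulegone [(5S)-5-methyl-2-(propan-2-ylidene)cyclohexan-1-one]
Product: 2 (2S,5S)-5-methyl-2-(propan-2-yl)cyclohexan-1-one (cis ketone)
Conditions: H2 (balloon), Pd/C (5 wt%), EtOAc, rt; filtration; careful chromatography on silica (pentane/Et2O) to remove the trans C2 epimer
Reagents that add atoms: none
Why: Heterogeneous hydrogenation should saturate only the conjugated exocyclic alkene; C5 comes unchanged from the chiral pool, while the new C2 centre arises from syn delivery of hydrogen to either face, so both C2 epimers are expected and the cis ketone is taken by separation under neutral conditions that avoid enolisation toward the more stable trans epimer.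

Step 2
Reactants: 2 (2S,5S)-5-methyl-2-(propan-2-yl)cyclohexan-1-one
Product: 4 (3S,6S)-3-methyl-6-(propan-2-yl)cyclohex-1-en-1-yl trifluoromethanesulfonate, via lithium enolate 3 (not isolated)
Conditions: LiN(i-Pr)2 (1.1 equiv, commercial solution), THF, −78 °C, ketone added slowly to the base; PhNTf2 (1.1 equiv), −78 to 0 °C
Reagents that add atoms: N-phenylbis(trifluoromethanesulfonimide), O=S(=O)(N(c1ccccc1)S(=O)(=O)C(F)(F)F)C(F)(F)F
Why: Kinetic deprotonation by the hindered amide should take a proton from the open C6 methylene and not from the isopropyl-bearing C2 methine, so the enolate forms irreversibly away from the stereocentre and O-sulfonylation locks the double bond there (regioselective enol triflate formation); slow addition of the ketone to excess base keeps free ketone from equilibrating the enolate.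

Step 3
Reactants: 4 (3S,6S)-3-methyl-6-(propan-2-yl)cyclohex-1-en-1-yl trifluoromethanesulfonate; 5 (E)-prop-1-en-1-ylboronic acid
Product: 6 (3S,6S)-3-methyl-6-(propan-2-yl)-1-[(1E)-prop-1-en-1-yl]cyclohex-1-ene
Conditions: Pd(PPh3)4 (5 mol%), K3PO4 (3 equiv), 1,4-dioxane/H2O, 70 °C; filtration through silica with pentane
Reagents that add atoms: none
Why: Suzuki–Miyaura coupling of an enol triflate with an alkenylboronic acid at zerovalent palladium; oxidative addition, transmetallation and reductive elimination all retain alkene geometry, so the E-propenyl group and the ring alkene position are transferred unchanged, and the two allylic stereocentres are not acidic enough to suffer under phosphate.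

Step 4
Reactants: 7 but-3-yn-2-ol, racemic (2 equiv)
Product: 8 octa-3,5-diyne-2,7-diol (meso and racemic forms together)
Conditions: CuCl (10 mol%), TMEDA (20 mol%), O2 (balloon), acetone, rt
Reagents that add atoms: none
Why: Hay variant of the Glaser oxidative homocoupling: two molecules of 7 are joined at their terminal alkyne carbons through monovalent copper acetylides, the two alkyne hydrogens ending up in water formed from O2. The alcohol is used because a terminal ynone would add the amine ligand in a conjugate sense, and the carbinol configuration is irrelevant since both centres are oxidised in step 5.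

Step 5
Reactants: 8 octa-3,5-diyne-2,7-diol
Product: 10 octa-3,5-diyne-2,7-dione, via 7-hydroxyocta-3,5-diyn-2-one 9 (not isolated)
Conditions: activated MnO2 (excess), CH2Cl2, rt, dark; filtration through Celite; solution concentrated cold and used at once
Reagents that add atoms: none
Why: Activated MnO2 oxidises propargylic alcohols selectively under neutral conditions, and isolation by filtration alone spares the strongly electrophilic diynedione any contact with base, nucleophile or aqueous reductant.

Step 6
Reactants: 6 (3S,6S)-3-methyl-6-(propan-2-yl)-1-[(1E)-prop-1-en-1-yl]cyclohex-1-ene (2.6 equiv); 10 octa-3,5-diyne-2,7-dione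
Product: 12 double adduct 1,1'-[(1S,1'S,4S,4'S)-1,1',6,6'-tetramethyl-4,4'-di(propan-2-yl)-1,1',2,2',3,3',4,4',6,6',8a,8a'-dodecahydro-8,8'-binaphthalene-7,7'-diyl]di(ethan-1-one) (half numbering of the target; epimer mixture at C6 and C8a of both halves), via mono-adduct 11 (not isolated)
Conditions: toluene (1 M in 10), BHT (1 mol%), 90 °C, sealed tube, Ar, dark; short silica plug, crude material taken on
Reagents that add atoms: none
Why: Each ynone unit of 10 is an electron-poor two-π component and 6 is an electron-rich diene whose s-cis form has only hydrogens on the inside (the ring bond at C8a and the methyl at C6 both point outward), so two successive thermal, concerted but asynchronous [4+2] cycloadditions are expected, the first giving 11 and the slower second one 12. The closest known reaction type is the Diels–Alder addition of 1-alkenylcyclohexenes to alkynyl ketones, applied here twice to one conjugated diyne. Each new ring is a cyclohexa-1,4-diene closed by an intermolecular suprafacial–suprafacial cycloaddition in which C8–C8a and C6–C7 form in one kinetic step, the bond from the ynone carbon remote from acetyl (C8) to C8a being the more advanced. The regiochemistry needed in both halves, acetyl on C7 next to the methyl-bearing C6, follows from matched polarisation: C8 is the conjugate-acceptor carbon of the ynone, and C8a is the more nucleophilic diene terminus because bonding there leaves the developing positive charge on the more substituted allyl fragment C4a–C5–C6 (tertiary at C4a, secondary at C6). The new sp3 centres C6 and C8a (four in all) are fixed relative to each other by suprafacial addition to the E-configured diene (C6–H and C8a–H cis), whereas the diene face relative to C1 and C4 is not controlled and need not be, because all four centres are flattened in step 7. C1 and C4 lie outside the reacting π system, and no acid or base is present that could move the ring double bonds toward them. Chemoselectivity rests on each alkyne reacting once, since the tetrasubstituted enone left in the adduct is too hindered to serve as a dienophile; excess diene, high concentration and a radical inhibitor are meant to favour the hindered second addition over polymerisation of 10.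

Step 7
Reactants: 12 double adduct (crude epimer mixture)
Product: 14 1,1'-[(1S,1'S,4S,4'S)-1,1',6,6'-tetramethyl-4,4'-di(propan-2-yl)-1,1',2,2',3,3',4,4'-octahydro-8,8'-binaphthalene-7,7'-diyl]di(ethan-1-one), via half-aromatised adduct 13 (not isolated)
Conditions: DDQ (2.3 equiv), benzene, rt to 50 °C
Reagents that add atoms: none
Why: Dehydrogenation of 1,4-cyclohexadienes by DDQ: hydride is taken from a doubly allylic ring position (C6 or C8a) and the cyclohexadienyl cation loses a proton, which should be much faster than attack at the singly activated C1–H and C4–H. The arenes formed carry an acetyl group and are too electron-poor for benzylic hydride abstraction at this temperature; the four transient centres vanish and the biaryl axis is created here.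

Step 8
Reactants: 14 biaryl diketone
Product: 16 (1S,1'S,4S,4'S)-1,1',6,6'-tetramethyl-4,4'-di(propan-2-yl)-1,1',2,2',3,3',4,4'-octahydro-8,8'-binaphthalene-7,7'-diyl diacetate, via keto acetate 15 (not isolated)
Conditions: m-CPBA (5 equiv), CF3CO2H (cat.), CH2Cl2, 0 °C to rt, dark; aq. Na2SO3 then NaHCO3 wash
Reagents that add atoms: m-chloroperoxybenzoic acid, OOC(=O)c1cccc(Cl)c1
Why: Baeyer–Villiger oxidation: in the tetrahedral peracid adduct of an aryl methyl ketone the electron-rich, fully alkylated aryl group should migrate in preference to methyl, and the two ortho substituents twist the carbonyl out of conjugation, which keeps it electrophilic toward the peracid. No stereocentre takes part.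

Step 9
Reactants: 16 biaryl diacetate
Product: 18 (1S,1'S,4S,4'S)-1,1',6,6'-tetramethyl-4,4'-di(propan-2-yl)-1,1',2,2',3,3',4,4'-octahydro-8,8'-binaphthalene-7,7'-diol (target), via monoacetate 17 (not isolated)
Conditions: K2CO3 (0.5 equiv), degassed MeOH/THF, rt to 40 °C, Ar; aq. NH4Cl
Reagents that add atoms: none
Why: Base-promoted methanolysis (transesterification) of aryl acetates is mild, non-oxidising and cannot epimerise the benzylic C1 and C4 centres; exclusion of air protects the electron-rich biphenol.

## Compound list

1 | (S)-pulegone, (5S)-5-methyl-2-(propan-2-ylidene)cyclohexan-1-one | C[C@H]1CCC(=C(C)C)C(=O)C1 | starting material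
2 | (2S,5S)-5-methyl-2-(propan-2-yl)cyclohexan-1-one (cis ketone) | O=C1C[C@@H](C)CC[C@H]1C(C)C | intermediate
3 | lithium (3S,6S)-3-methyl-6-(propan-2-yl)cyclohex-1-en-1-olate | [Li]OC1=C[C@@H](C)CC[C@H]1C(C)C | intermediate
4 | (3S,6S)-3-methyl-6-(propan-2-yl)cyclohex-1-en-1-yl trifluoromethanesulfonate | FC(F)(F)S(=O)(=O)OC1=C[C@@H](C)CC[C@H]1C(C)C | intermediate
5 | (E)-prop-1-en-1-ylboronic acid | C/C=C/B(O)O | starting material
6 | (3S,6S)-3-methyl-6-(propan-2-yl)-1-[(1E)-prop-1-en-1-yl]cyclohex-1-ene | C/C=C/C1=C[C@@H](C)CC[C@H]1C(C)C | intermediate
7 | but-3-yn-2-ol (racemic) | CC(O)C#C | starting material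
8 | octa-3,5-diyne-2,7-diol | CC(O)C#CC#CC(C)O | intermediate
9 | 7-hydroxyocta-3,5-diyn-2-one | CC(O)C#CC#CC(C)=O | intermediate
10 | octa-3,5-diyne-2,7-dione | CC(=O)C#CC#CC(C)=O | intermediate
11 | 4-[(1S,4S)-7-acetyl-1,6-dimethyl-4-(propan-2-yl)-1,2,3,4,6,8a-hexahydronaphthalen-8-yl]but-3-yn-2-one (half numbering; C6/C8a epimers) | CC1C=C2[C@H](C(C)C)CC[C@H](C)C2C(C#CC(C)=O)=C1C(C)=O | intermediate
12 | 1,1'-[(1S,1'S,4S,4'S)-1,1',6,6'-tetramethyl-4,4'-di(propan-2-yl)-1,1',2,2',3,3',4,4',6,6',8a,8a'-dodecahydro-8,8'-binaphthalene-7,7'-diyl]di(ethan-1-one) (C6/C8a epimers) | CC1C=C2[C@H](C(C)C)CC[C@H](C)C2C(=C1C(C)=O)C1=C(C(C)=O)C(C)C=C2[C@H](C(C)C)CC[C@H](C)C12 | intermediate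
13 | half-aromatised adduct: one half as in 14, the other as in 12 | Cc1cc2c(c(C3=C(C(C)=O)C(C)C=C4[C@H](C(C)C)CC[C@H](C)C34)c1C(C)=O)[C@@H](C)CC[C@H]2C(C)C | intermediate
14 | 1,1'-[(1S,1'S,4S,4'S)-1,1',6,6'-tetramethyl-4,4'-di(propan-2-yl)-1,1',2,2',3,3',4,4'-octahydro-8,8'-binaphthalene-7,7'-diyl]di(ethan-1-one) | Cc1cc2c(c(-c3c(C(C)=O)c(C)cc4c3[C@@H](C)CC[C@H]4C(C)C)c1C(C)=O)[C@@H](C)CC[C@H]2C(C)C | intermediate
15 | keto acetate: 14 with one acetyl replaced by acetoxy | Cc1cc2c(c(-c3c(C(C)=O)c(C)cc4c3[C@@H](C)CC[C@H]4C(C)C)c1OC(C)=O)[C@@H](C)CC[C@H]2C(C)C | intermediate
16 | (1S,1'S,4S,4'S)-1,1',6,6'-tetramethyl-4,4'-di(propan-2-yl)-1,1',2,2',3,3',4,4'-octahydro-8,8'-binaphthalene-7,7'-diyl diacetate | Cc1cc2c(c(-c3c(OC(C)=O)c(C)cc4c3[C@@H](C)CC[C@H]4C(C)C)c1OC(C)=O)[C@@H](C)CC[C@H]2C(C)C | intermediate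
17 | monoacetate: 16 with one acetoxy replaced by hydroxyl | Cc1cc2c(c(-c3c(OC(C)=O)c(C)cc4c3[C@@H](C)CC[C@H]4C(C)C)c1O)[C@@H](C)CC[C@H]2C(C)C | intermediate
18 | (1S,1'S,4S,4'S)-1,1',6,6'-tetramethyl-4,4'-di(propan-2-yl)-1,1',2,2',3,3',4,4'-octahydro-8,8'-binaphthalene-7,7'-diol; systematic numbering (5S,5'S,8S,8'S)-3,3',8,8'-tetramethyl-5,5'-di(propan-2-yl)-5,5',6,6',7,7',8,8'-octahydro-[1,1'-binaphthalene]-2,2'-diol | Cc1cc2c(c(-c3c(O)c(C)cc4c3[C@@H](C)CC[C@H]4C(C)C)c1O)[C@@H](C)CC[C@H]2C(C)C | target

## Step count and least certain steps

Total: 9 steps. Longest linear sequence: 7 steps (steps 1, 2, 3, 6, 7, 8, 9); the dienophile branch (steps 4 and 5) joins at step 6.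

**Step 6 (key step).**
- What may go wrong: the sequence may stall after the first cycloaddition. The remaining alkyne is less electron-poor and its reacting carbon is now flanked by a bulky ring, so thermal polymerisation of 10 and 11 can outrun the second addition. Regioselectivity may also leak, since both diene termini are monoalkylated and only the C4a substituent tips the balance.
- Fallback, from 6 back to the route at 18: 6 is heated with commercial but-3-yn-2-one (CC(=O)C#C) in toluene to give the single cycloadduct 1-[(1S,4S)-1,6-dimethyl-4-(propan-2-yl)-1,2,3,4,6,8a-hexahydronaphthalen-7-yl]ethan-1-one F1, where one unhindered ynone reacts and regioisomers can be removed at the monomer stage. DDQ gives (1S,4S)-7-acetylcalamenene F2, peracid oxidation gives (1S,4S)-7-acetoxycalamenene F3, and methanolysis gives (1S,4S)-7-hydroxycalamenene F4. Aerobic oxidative phenol coupling (CuCl/TMEDA, O2) then joins two molecules of F4 at C8, the only free position ortho to the hydroxyl (C6 and the para position C4a are blocked), to reach 18.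

**Step 1.**
- What may go wrong: poor facial selectivity in hydrogen delivery to C2, a hard separation of two epimeric ketones of nearly equal polarity, and drift toward the trans epimer by enolisation on the adsorbent.
- Fallback, from 1 back at 2: the hydrogenation is run as in step 1 without separation, giving 2 together with its epimer (2R,5S)-5-methyl-2-(propan-2-yl)cyclohexan-1-one F5. The mixture is heated with pyrrolidine and catalytic TsOH with azeotropic removal of water to give the enamine 1-[(3S,6S)-3-methyl-6-(propan-2-yl)cyclohex-1-en-1-yl]pyrrolidine F6. Reversible enamine–iminium tautomerism equilibrates C2, and allylic strain between the amine and the isopropyl group should favour the isomer with pseudoaxial isopropyl and pseudoequatorial methyl, which is the cis series. Cold buffered hydrolysis (aq. AcOH/NaOAc) protonates C6 and returns 2 without touching C2.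

**Step 7.**
- What may go wrong: over-oxidation, by hydride loss from the allylic C4–H or later from benzylic C1–H or C4–H, would start dehydrogenation of the saturated ring and erase stereocentres. The acidic hydroquinone may also shift ring double bonds before oxidation.
- Fallback, from 12 back at 14: 12 is treated with DBU under air in MeCN. Deprotonation at C8a (γ to the acetyl carbonyl) gives an extended enolate that is trapped by O2 and loses hydrogen peroxide to give the arene. This base-mediated autoxidation cannot abstract hydride from non-activated benzylic positions and forms no isolable new compound.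

**Step 8.**
- What may go wrong: slow peracid addition to the doubly ortho-flanked carbonyl, so that the reaction stops at 15 or the oxidant turns on the electron-rich ring.
- Fallback, from 14 back at 18: LiAlH4 reduces both ketones to the bis(1-hydroxyethyl) biaryl F7 (carbinol epimers, irrelevant). H2O2 with BF3·OEt2 in CH2Cl2 exchanges hydroxyl for hydroperoxyl through the benzylic cation to give the bis(1-hydroperoxyethyl) biaryl F8, which is not isolated. Acid-induced Hock rearrangement (aryl shift from carbon to oxygen) and hydrolysis of the resulting oxocarbenium ion release acetaldehyde and 18, bypassing 16.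

## Further compounds

F1 | step 6 | 1-[(1S,4S)-1,6-dimethyl-4-(propan-2-yl)-1,2,3,4,6,8a-hexahydronaphthalen-7-yl]ethan-1-one (half numbering; C6/C8a epimers) | CC1C=C2[C@H](C(C)C)CC[C@H](C)C2C=C1C(C)=O
F2 | step 6 | (1S,4S)-7-acetylcalamenene, 1-[(5S,8S)-3,8-dimethyl-5-(propan-2-yl)-5,6,7,8-tetrahydronaphthalen-2-yl]ethan-1-one | Cc1cc2c(cc1C(C)=O)[C@@H](C)CC[C@H]2C(C)C
F3 | step 6 | (1S,4S)-7-acetoxycalamenene, (5S,8S)-3,8-dimethyl-5-(propan-2-yl)-5,6,7,8-tetrahydronaphthalen-2-yl acetate | Cc1cc2c(cc1OC(C)=O)[C@@H](C)CC[C@H]2C(C)C
F4 | step 6 | (1S,4S)-7-hydroxycalamenene, (5S,8S)-3,8-dimethyl-5-(propan-2-yl)-5,6,7,8-tetrahydronaphthalen-2-ol | Cc1cc2c(cc1O)[C@@H](C)CC[C@H]2C(C)C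
F5 | step 1 | (2R,5S)-5-methyl-2-(propan-2-yl)cyclohexan-1-one (trans ketone) | O=C1C[C@@H](C)CC[C@@H]1C(C)C
F6 | step 1 | 1-[(3S,6S)-3-methyl-6-(propan-2-yl)cyclohex-1-en-1-yl]pyrrolidine | C1CCN(C1)C1=C[C@@H](C)CC[C@H]1C(C)C
F0 | step 7 | none | none
F7 | step 8 | 1,1'-[(1S,1'S,4S,4'S)-1,1',6,6'-tetramethyl-4,4'-di(propan-2-yl)-1,1',2,2',3,3',4,4'-octahydro-8,8'-binaphthalene-7,7'-diyl]di(ethan-1-ol) (carbinol epimers) | Cc1cc2c(c(-c3c(C(C)O)c(C)cc4c3[C@@H](C)CC[C@H]4C(C)C)c1C(C)O)[C@@H](C)CC[C@H]2C(C)C
F8 | step 8 | corresponding bis(1-hydroperoxyethyl) biaryl (not isolated) | Cc1cc2c(c(-c3c(C(C)OO)c(C)cc4c3[C@@H](C)CC[C@H]4C(C)C)c1C(C)OO)[C@@H](C)CC[C@H]2C(C)C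
A1 | alternative 1 | biaryl tetrakis(N,N-diisopropylcarbamate) of the four benzylic carbinols (7,7'-dimethoxy, 6,6'-dimethyl) | COc1c(C)cc([C@@H](C(C)C)OC(=O)N(C(C)C)C(C)C)c([C@H](C)OC(=O)N(C(C)C)C(C)C)c1-c1c(OC)c(C)cc([C@@H](C(C)C)OC(=O)N(C(C)C)C(C)C)c1[C@H](C)OC(=O)N(C(C)C)C(C)C
A2 | alternative 1 | vinylboronic acid pinacol ester | C=CB1OC(C)(C)C(C)(C)O1
A3 | alternative 1 | biaryl tetrakis(tertiary benzylic pinacol boronate) with four vinyl groups | COc1c(C)cc([C@@](B2OC(C)(C)C(C)(C)O2)(C=C)C(C)C)c([C@@](B2OC(C)(C)C(C)(C)O2)(C)C=C)c1-c1c(OC)c(C)cc([C@@](B2OC(C)(C)C(C)(C)O2)(C=C)C(C)C)c1[C@@](B2OC(C)(C)C(C)(C)O2)(C)C=C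
A4 | alternative 2 | hexayne: central 1,3-diyne, two chiral 1,7-diyne tethers, two diisopropylsilyl propargyl ether links ending in alkynyl pinacol boronates | CC1(C)OB(OC1(C)C)C#CCO[Si](C(C)C)(C(C)C)C#C[C@H](C(C)C)CC[C@H](C)C#CC#C[C@@H](C)CC[C@@H](C(C)C)C#C[Si](C(C)C)(C(C)C)OCC#CB1OC(C)(C)C(C)(C)O1
A5 | alternative 2 | biaryl bis(benzoxasilole) bis(pinacol boronate) | CC1(C)OB(OC1(C)C)c1c2CO[Si](C(C)C)(C(C)C)c2c2c(c1-c1c(B3OC(C)(C)C(C)(C)O3)c3CO[Si](C(C)C)(C(C)C)c3c3c1[C@@H](C)CC[C@H]3C(C)C)[C@@H](C)CC[C@H]2C(C)C
A6 | alternative 3 | 2,2'-dimethoxy-3,3'-dimethyl-6,6'-bis(trimethylsilyl)-[1,1'-biphenyl]-5,5'-diyl bis(trifluoromethanesulfonate), one atropisomer (axis not encoded) | COc1c(C)cc(OS(=O)(=O)C(F)(F)F)c([Si](C)(C)C)c1-c1c(OC)c(C)cc(OS(=O)(=O)C(F)(F)F)c1[Si](C)(C)C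
A7 | alternative 3 | (2E,4E)-6-methylhepta-2,4-diene | C/C=C/C=C/C(C)C
A8 | alternative 3 | 2,3-didehydro bis(methyl ether) of the target (1,4-dihydronaphthalene halves) | COc1c(C)cc2c(c1-c1c(OC)c(C)cc3c1[C@@H](C)C=C[C@H]3C(C)C)[C@@H](C)C=C[C@H]2C(C)C
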